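**Analysis of the target**

Mururin C is a fully aromatic 2-arylbenzofuran. Ring A (the benzo ring) carries a methoxy group at C7 and a 3-hydroxypropyl chain at C5; the furan ring carries a formyl group at C3 and ring C, a 3-methoxy-4,5-dihydroxyphenyl group, at C2. There are no stereocentres and no configured double bond, so the problem is one of regiochemistry and functional-group tolerance only. The sensitive groups are the free catechol of ring C (easily oxidized, and a strong nucleophile towards carbon electrophiles), the C3 aldehyde (a vinylogous formate through O1, stable to acid but not to organometallic or hydride reagents) and the primary alcohol. The difficulty lies in the fully substituted C2/C3 pair: two different carbon substituents must each be placed on its own furan carbon without acylating either electron-rich benzene ring, and the route must end with a free catechol beside an aldehyde. The strategy rests on the O1–C2=C3 unit being an enol ether. In a 2,3-unsubstituted benzofuran the C2–H is the most acidic proton and C3 is the nucleophilic carbon, so ring C can be delivered to C2 as a nucleophile on boron and the formyl carbon to C3 as a cation, in one operation. Ring A with its substituents is the skeleton of dihydroferulic acid and ring C that of 3-methoxycatechol, so both rings can be bought and only the two bonds at C2 and C3 need to be made.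

**Retrosynthetic reasoning**

Mururin C 17 is traced back to the protected acetal 16. The aldehyde is masked as a dimethyl acetal, the catechol as two methoxymethyl ethers and the alcohol as a silyl ether. All three masks are acid-labile, so one treatment with aqueous acid should reveal everything, and the catechol and aldehyde never have to face the organometallic chemistry.

In 16 the C2–C1′ bond (to ring C) and the bond from C3 to the acetal carbon are cut together. These two bonds flank the enol ether, and they are the only skeletal bonds not already present in bought material. The precursors are the bare ring A benzofuran 6, the ring C boronic ester 9 and the orthoester 10 as the one-carbon source. Forward, 6 is deprotonated at C2 to 12, which adds to 9 to give the boronate 13. The cation 11, made from 10, must then bond to C3 while ring C shifts from boron to C2 (giving 14). Oxidation to the hemiketal 15 and loss of water restore the furan. The gain is convergence: two bonds in one operation, no ring construction, and C3 delivered at the aldehyde oxidation level.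

The benzofuran 6 is traced through the alcohol 5 and the ester 4 to the aryl ether 3, cutting the C3–C3a bond. Compound 3 comes from the phenol 1 and the bromoacetal 2 by cutting the O1–C2 bond. Only one position ortho to the ether oxygen of 3 is free, so the acid-catalysed ring closure can give only the 7-methoxy-5-substituted benzofuran. The ester is kept through the acidic cyclization and is reduced and silylated afterwards, because a silyl ether or free alcohol would not survive it cleanly.

The boronic ester 9 is traced to the bis-ether 8 by cutting the C–B bond, and 8 to the catechol 7. In the 1,2,3-trisubstituted ring of 8 only one C–H has no ortho neighbour. A sterically governed iridium-catalysed C–H borylation should therefore place boron exactly where ring C must join C2, and no halogenated ring C building block is needed.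

**Alternatives that were turned down**

Alternative 1: Biomimetic oxidative coupling with late aromatization.
- Disconnection: the C3–C3a and O1–C2 bonds, leading to methyl (E)-3-(3-benzyloxy-4-hydroxy-5-methoxyphenyl)acrylate A1 and dihydroconiferyl alcohol A2.
- Forward key step: a heterogeneous silver-based one-electron oxidant turns both phenols into phenoxyl radicals. Carbon 8 of A1 bonds to the free ortho carbon of A2, and the ring A phenol closes onto the quinone methide so formed, giving the racemic trans-dihydrobenzofuran ester A3.
- For: one step makes two bonds and the furan ring from two phenylpropanoids; the C3 carbon is in place; every step is a known reaction type and no organometallic reagent is needed. On precedent it is stronger than the chosen route.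
- Against: the pairing of two different radicals is not controlled. A2 can dimerize through its ortho carbon or oxygen, and A1 can couple 8–8 or 8–O, so the cross product is one of several. The two stereocentres set are discarded. Dehydrogenation of A3 with a quinone-type oxidant needs the free para-phenol protected first. The ester needs a reduction–oxidation pair beside a free primary alcohol. Hydrogenolysis of the benzyl ether at the end competes with reduction of the aldehyde. A1 itself needs a regioselective mono-benzylation of a catechol. The count comes to about ten steps.
- Comparison: the chosen strategy offers polarity-controlled pairing at C2 and C3, the aromatic oxidation level from the start, and a one-operation end game.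

Alternative 2: Ring A built on a 2-arylfuran by Stobbe benzannulation.
- Disconnection: ring A is taken apart at C7–C7a and C4–C5, leading to 5-[3,4-bis(benzyloxy)-5-methoxyphenyl]furan-3-carbaldehyde A4 and dimethyl succinate A5, which condense to the half-ester A6.
- Forward key step: a carboxylic anhydride with its sodium salt activates the acid of A6 as a mixed anhydride. The acyl carbon attacks the furan α-carbon, and enolization and acetylation give methyl 7-acetoxy-2-[3,4-bis(benzyloxy)-5-methoxyphenyl]benzofuran-5-carboxylate A7.
- For: a dependable benzannulation that uses the most nucleophilic furan carbon. Its regiochemistry is at least as secure as that of the chosen key step.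
- Against: A7 has no C3 substituent, an ester where a three-carbon chain is needed, and an acetate where a methyl ether is needed. That means a later C3 formylation, an acetate-to-methyl-ether exchange and a two-carbon homologation, the last clashing with the benzyl ethers if an alkene is hydrogenated. Ring A is built from scratch although it can be bought complete. The count is well above twelve steps.
- Comparison: the chosen strategy buys ring A fully substituted and places the risk in one step instead of spreading the effort over a long functional-group sequence.

Alternative 3: Acyl-lactone to furan-ester transposition.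
- Disconnection: the O1–C2 bond, leading to the 3-aroylbenzofuran-2(3H)-one A8.
- Forward key step: methanolic mineral acid opens the lactone to a methyl ester, and the freed phenol condenses with the aroyl ketone to give the 2-arylbenzofuran-3-carboxylate A9.
- For: the positions of ring C and of the C3 carbon are fixed without ambiguity, aromatization drives the step, and the reaction type is known. Here it is stronger than the chosen route.
- Against: A8 needs an arylacetic acid ortho to the phenol of ring A, which takes several steps from a dihydroferulate, and then a C-acylation that competes with O-acylation. A9 carries two esters, so both must be reduced and the heteroaryl carbinol re-oxidized selectively. The benzyl ethers must then be removed beside the aldehyde. The count is about eleven steps.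
- Comparison: the chosen strategy is shorter by several steps and brings C3 in as a masked aldehyde that is released together with the protecting groups. The price is one unprecedented step.

Key step: step 7

Assumption: compounds 1, 2, 7 and 10 are taken as catalogue chemicals. The dimethyl acetal 2 is used instead of the diethyl acetal so that the alcohol released in step 2 is the same as that of the methyl ester and no ester exchange can occur.

**Route**

Step 1
Reactants: 1 methyl dihydroferulate [methyl 3-(4-hydroxy-3-methoxyphenyl)propanoate]; 2 bromoacetaldehyde dimethyl acetal (2-bromo-1,1-dimethoxyethane)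
Product: 3 methyl 3-[4-(2,2-dimethoxyethoxy)-3-methoxyphenyl]propanoate
Conditions: K2CO3, DMF, 110 °C
Reagents that add atoms: none
Why: Williamson ether synthesis; the phenoxide of 1 displaces bromide from the primary carbon of 2 (a slow SN2 next to an acetal, hence the heating), and the ester is untouched by anhydrous carbonate.

Step 2
Reactants: 3 methyl 3-[4-(2,2-dimethoxyethoxy)-3-methoxyphenyl]propanoate
Product: 4 methyl 3-(7-methoxybenzofuran-5-yl)propanoate
Conditions: Amberlyst 15, PhCl, 125 °C, MeOH distilled off
Reagents that add atoms: none
Why: Acid-catalysed cyclodehydration of an aryloxyacetaldehyde acetal (intramolecular Friedel–Crafts attack of the oxocarbenium ion, then loss of methanol); only one position ortho to the ether oxygen is free, so only the 7-methoxy-5-substituted benzofuran can form.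

Step 3
Reactants: 4 methyl 3-(7-methoxybenzofuran-5-yl)propanoate
Product: 5 3-(7-methoxybenzofuran-5-yl)propan-1-ol
Conditions: LiAlH4, THF, 0 °C to rt
Reagents that add atoms: none
Why: Hydride reduction of an ester to the primary alcohol; the benzofuran and the aryl methyl ether are inert to LiAlH4.

Step 4
Reactants: 5 3-(7-methoxybenzofuran-5-yl)propan-1-ol
Product: 6 tert-butyl[3-(7-methoxybenzofuran-5-yl)propoxy]dimethylsilane
Conditions: TBSCl, imidazole, CH2Cl2, rt
Reagents that add atoms: tert-butyldimethylsilyl chloride, CC(C)(C)[Si](C)(C)Cl
Why: Imidazole-promoted silylation of a primary alcohol; the silyl ether removes the only acidic O–H before the organolithium step and is stable to n-BuLi at low temperature.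

Step 5
Reactants: 7 3-methoxycatechol (3-methoxybenzene-1,2-diol)
Product: 8 1-methoxy-2,3-bis(methoxymethoxy)benzene
Conditions: MOMCl, i-Pr2NEt, CH2Cl2, 0 °C to rt
Reagents that add atoms: chloromethyl methyl ether, COCCl
Why: O-alkylation of both phenols with an α-chloro ether; the MOM ethers tolerate organolithium and boronate chemistry and are cleaved by aqueous acid at the end.

Step 6
Reactants: 8 1-methoxy-2,3-bis(methoxymethoxy)benzene
Product: 9 2-[3-methoxy-4,5-bis(methoxymethoxy)phenyl]-4,4,5,5-tetramethyl-1,3,2-dioxaborolane
Conditions: [Ir(OMe)(cod)]2 (cat.), dtbpy, B2pin2 (0.6 equiv), THF, 80 °C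
Reagents that add atoms: bis(pinacolato)diboron, CC1(C)OB(OC1(C)C)B1OC(C)(C)C(C)(C)O1
Why: Iridium-catalysed aromatic C–H borylation, which is governed by sterics; in the 1,2,3-trisubstituted ring of 8 only C5 has no ortho substituent, so boron should enter meta to the methoxy group and para to the central MOM ether.

Step 7
Reactants: 6 tert-butyl[3-(7-methoxybenzofuran-5-yl)propoxy]dimethylsilane; 9 2-[3-methoxy-4,5-bis(methoxymethoxy)phenyl]-4,4,5,5-tetramethyl-1,3,2-dioxaborolane; 10 trimethyl orthoformate
Product: 16 tert-butyl[3-(3-(dimethoxymethyl)-7-methoxy-2-[3-methoxy-4,5-bis(methoxymethoxy)phenyl]benzofuran-5-yl)propoxy]dimethylsilane, via dimethoxycarbenium tetrafluoroborate 11 (not isolated), via 2-lithiobenzofuran 12 (not isolated), via lithium boronate complex 13 (not isolated), via 2-boryl-2,3-dihydrobenzofuran 14 (not isolated), via hemiketal 15 (not isolated)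
Conditions: 6, n-BuLi, THF, −78 °C; 9, −78 °C to rt; solvent exchange to CH2Cl2; 11 [from 10, BF3·OEt2, CH2Cl2, −30 °C], −78 to 0 °C; NaBO3·4H2O, THF/H2O, 0 °C to rt; PPTS, 4 Å MS, toluene, 50 °C
Reagents that add atoms: none
Why: Proposed new method: n-BuLi removes the C2 proton of 6 (the most acidic C–H, next to O1) to give 12, which adds to the vacant orbital on boron of 9 to give the tetracoordinate boronate 13; the C2=C3 bond of 13 is an enol ether made more electron-rich by the anionic boron, so cation 11 should bond to C3, and as positive charge grows at C2 (stabilized by O1) the ring C aryl group shifts from boron to C2 anti to the incoming electrophile, giving 14. The closest known reaction type is the electrophile-induced 1,2-metallate rearrangement of indol-2-yl and furan-2-yl boronate complexes (Zweifel-type three-component coupling); a dialkoxycarbenium ion has not been used as the electrophile on a benzofuran-2-yl boronate, but such ions are established one-carbon electrophiles for silyl enol ethers, which C3 of 13 resembles. Perborate oxidation then replaces boron on C2 by OH with retention to give hemiketal 15, and PPTS ionizes the C2–OH bond to a cation stabilized by O1 and ring C that loses H3, restoring the aromatic furan of 16. The step forms the C3–CH(OMe)2 and C2–C1′ bonds and closes no new ring; should 15 open to its keto-phenol tautomer, the furan ring re-forms by 5-exo-trig addition of the phenol to the ketone before dehydration. The two stereocentres of 14 (C2 and C3, aryl and acetal trans from the anti addition) are both erased on aromatization, so no stereocontrol is needed. The selectivities required are C2 lithiation instead of metalation ortho to the C7 methoxy group (secured by the higher acidity of the furan α-proton), attack of 11 at C3 and not at a boron-bound carbon or a pinacol oxygen (secured by the enol-ether polarization), migration of aryl and not of a pinacol oxygen (the B–aryl bond aligns with the developing cationic orbital at C2), and closure through the ketone and not through the acetal carbon during aromatization (the acetal stays un-ionized under a weak acid with water excluded). Perborate is used instead of alkaline peroxide because the ring-opened form of 15 is a β-keto acetal that could lose methoxide by E1cB elimination in strong base.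

Step 8
Reactants: 16 tert-butyl[3-(3-(dimethoxymethyl)-7-methoxy-2-[3-methoxy-4,5-bis(methoxymethoxy)phenyl]benzofuran-5-yl)propoxy]dimethylsilane
Product: 17 Mururin C [2-(3,4-dihydroxy-5-methoxyphenyl)-5-(3-hydroxypropyl)-7-methoxybenzofuran-3-carbaldehyde]
Conditions: 3 M aq HCl, THF, 40 °C
Reagents that add atoms: water, O
Why: Acid hydrolysis of three acid-labile masks in one operation (dimethyl acetal to aldehyde, two MOM acetals to the catechol, silyl ether to the alcohol); the benzofuran core, the aryl methyl ethers and the conjugated aldehyde are stable to dilute aqueous acid.

**Compound list**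

1 | methyl dihydroferulate [methyl 3-(4-hydroxy-3-methoxyphenyl)propanoate] | COC(=O)CCc1ccc(O)c(OC)c1 | starting material
2 | bromoacetaldehyde dimethyl acetal (2-bromo-1,1-dimethoxyethane) | COC(CBr)OC | starting material
3 | methyl 3-[4-(2,2-dimethoxyethoxy)-3-methoxyphenyl]propanoate | COC(=O)CCc1ccc(OCC(OC)OC)c(OC)c1 | intermediate
4 | methyl 3-(7-methoxybenzofuran-5-yl)propanoate | COC(=O)CCc1cc(OC)c2occc2c1 | intermediate
5 | 3-(7-methoxybenzofuran-5-yl)propan-1-ol | OCCCc1cc(OC)c2occc2c1 | intermediate
6 | tert-butyl[3-(7-methoxybenzofuran-5-yl)propoxy]dimethylsilane | COc1cc(CCCO[Si](C)(C)C(C)(C)C)cc2ccoc12 | intermediate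
7 | 3-methoxycatechol (3-methoxybenzene-1,2-diol) | COc1cccc(O)c1O | starting material
8 | 1-methoxy-2,3-bis(methoxymethoxy)benzene | COCOc1cccc(OC)c1OCOC | intermediate
9 | 2-[3-methoxy-4,5-bis(methoxymethoxy)phenyl]-4,4,5,5-tetramethyl-1,3,2-dioxaborolane | COc1cc(B2OC(C)(C)C(C)(C)O2)cc(OCOC)c1OCOC | intermediate
10 | trimethyl orthoformate | COC(OC)OC | starting material
11 | dimethoxycarbenium tetrafluoroborate (made from 10, used at once) | CO[CH+]OC.F[B-](F)(F)F | intermediate
12 | {5-[3-(tert-butyldimethylsilyloxy)propyl]-7-methoxybenzofuran-2-yl}lithium | [Li]c1cc2cc(CCCO[Si](C)(C)C(C)(C)C)cc(OC)c2o1 | intermediate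
13 | lithium boronate complex: boron bound to pinacolate, to ring C and to C2 of the benzofuran | [Li+].COc1cc([B-]2(OC(C)(C)C(C)(C)O2)c2cc3cc(CCCO[Si](C)(C)C(C)(C)C)cc(OC)c3o2)cc(OCOC)c1OCOC | intermediate
14 | 2-boryl-2,3-dihydrobenzofuran: C2 bears ring C and Bpin, C3 bears CH(OMe)2; ring C and acetal trans; racemic, one enantiomer drawn | COC(OC)[C@H]1c2cc(CCCO[Si](C)(C)C(C)(C)C)cc(OC)c2O[C@]1(B1OC(C)(C)C(C)(C)O1)c1cc(OC)c(OCOC)c(OCOC)c1 | intermediate
15 | hemiketal: 2-aryl-3-(dimethoxymethyl)-2-hydroxy-2,3-dihydrobenzofuran; racemic, drawn as formed with retention at C2, which can epimerize through the open keto-phenol | COC(OC)[C@H]1c2cc(CCCO[Si](C)(C)C(C)(C)C)cc(OC)c2O[C@]1(O)c1cc(OC)c(OCOC)c(OCOC)c1 | intermediate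
16 | tert-butyl[3-(3-(dimethoxymethyl)-7-methoxy-2-[3-methoxy-4,5-bis(methoxymethoxy)phenyl]benzofuran-5-yl)propoxy]dimethylsilane | COC(OC)c1c(-c2cc(OC)c(OCOC)c(OCOC)c2)oc2c(OC)cc(CCCO[Si](C)(C)C(C)(C)C)cc12 | intermediate
17 | Mururin C [2-(3,4-dihydroxy-5-methoxyphenyl)-5-(3-hydroxypropyl)-7-methoxybenzofuran-3-carbaldehyde] | COc1cc(-c2oc3c(OC)cc(CCCO)cc3c2C=O)cc(O)c1O | target

**Step count and risks**

Total: 8 steps. Longest linear sequence: 6 steps (steps 1, 2, 3, 4, 7, 8); the ring C branch is steps 5 and 6.

Step 7 (key step, proposed new method). Three things may go wrong.
- The carbenium ion may transfer a methyl group to, or be captured by, a pinacol oxygen of the boronate instead of bonding to C3. The boronate would then collapse and the two halves be returned uncoupled.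
- The electrophile may add at C3 without the aryl shift following.
- During aromatization the hemiketal may open and re-close through the acetal carbon, which would move ring C onto a ketone at C3.

The fallback uses known chemistry and sets out from 6. Lithiation at C2 (n-BuLi, THF, −78 °C) and quenching with I2 should give tert-butyl[3-(2-iodo-7-methoxybenzofuran-5-yl)propoxy]dimethylsilane F1. Suzuki–Miyaura coupling of F1 with 9 (Pd(dppf)Cl2, K3PO4, dioxane/H2O, 80 °C) should give the 2-arylbenzofuran tert-butyl[3-(7-methoxy-2-[3-methoxy-4,5-bis(methoxymethoxy)phenyl]benzofuran-5-yl)propoxy]dimethylsilane F2. Electrophilic iodination at the enol-ether carbon C3 (NIS, MeCN, 0 °C) should give the 3-iodo compound tert-butyl[3-(3-iodo-7-methoxy-2-[3-methoxy-4,5-bis(methoxymethoxy)phenyl]benzofuran-5-yl)propoxy]dimethylsilane F3. Iodine–magnesium exchange (i-PrMgCl·LiCl, THF, −20 °C; the magnesium species avoids the ring opening to which 3-lithiobenzofurans are prone) and quenching with DMF should give the protected aldehyde 5-[3-(tert-butyldimethylsilyloxy)propyl]-7-methoxy-2-[3-methoxy-4,5-bis(methoxymethoxy)phenyl]benzofuran-3-carbaldehyde F4. The conditions of step 8 then remove the MOM and silyl groups of F4, and the fallback comes back to the route at 17. It costs three more steps.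

Step 2. The oxocarbenium ion from the acetal may react between molecules and give oligomers instead of closing the ring, because the carbon of closure is activated only by the ortho ether oxygen. The fallback sets out from 1. Iodination ortho to the phenol (NIS, MeCN) should give methyl 3-(4-hydroxy-3-iodo-5-methoxyphenyl)propanoate F5. Sonogashira coupling with ethynyltrimethylsilane and in situ 5-endo cyclization (Pd(PPh3)2Cl2, CuI, Et3N, DMF, 70 °C) should give methyl 3-[7-methoxy-2-(trimethylsilyl)benzofuran-5-yl]propanoate F6. Protodesilylation (TBAF, THF) returns to the route at 4. Here the furan ring is closed by O–C bond formation onto an alkyne and not by Friedel–Crafts attack.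

Step 8. The formaldehyde set free from the MOM groups, or the methoxymethyl cation before it, may attack the electron-rich free catechol ring. Loss of the second MOM group may also lag and call for more forcing acid. The fallback sets out from 16 and changes the order of unmasking. Anhydrous HCl in MeOH at rt should cleave the MOM and silyl ethers while the solvent traps the one-carbon unit as its dimethyl acetal and keeps the aldehyde masked. This should give 5-[3-(dimethoxymethyl)-5-(3-hydroxypropyl)-7-methoxybenzofuran-2-yl]-3-methoxybenzene-1,2-diol F7. Brief hydrolysis of F7 (PPTS, acetone/H2O, rt) returns to the route at 17.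

**Further compounds**

F1 | step 7 | tert-butyl[3-(2-iodo-7-methoxybenzofuran-5-yl)propoxy]dimethylsilane | COc1cc(CCCO[Si](C)(C)C(C)(C)C)cc2cc(I)oc12
F2 | step 7 | tert-butyl[3-(7-methoxy-2-[3-methoxy-4,5-bis(methoxymethoxy)phenyl]benzofuran-5-yl)propoxy]dimethylsilane | COc1cc(-c2cc3cc(CCCO[Si](C)(C)C(C)(C)C)cc(OC)c3o2)cc(OCOC)c1OCOC
F3 | step 7 | tert-butyl[3-(3-iodo-7-methoxy-2-[3-methoxy-4,5-bis(methoxymethoxy)phenyl]benzofuran-5-yl)propoxy]dimethylsilane | COc1cc(-c2oc3c(OC)cc(CCCO[Si](C)(C)C(C)(C)C)cc3c2I)cc(OCOC)c1OCOC
F4 | step 7 | 5-[3-(tert-butyldimethylsilyloxy)propyl]-7-methoxy-2-[3-methoxy-4,5-bis(methoxymethoxy)phenyl]benzofuran-3-carbaldehyde | COc1cc(-c2oc3c(OC)cc(CCCO[Si](C)(C)C(C)(C)C)cc3c2C=O)cc(OCOC)c1OCOC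
F5 | step 2 | methyl 3-(4-hydroxy-3-iodo-5-methoxyphenyl)propanoate | COC(=O)CCc1cc(I)c(O)c(OC)c1
F6 | step 2 | methyl 3-[7-methoxy-2-(trimethylsilyl)benzofuran-5-yl]propanoate | COC(=O)CCc1cc(OC)c2oc([Si](C)(C)C)cc2c1
F7 | step 8 | 5-[3-(dimethoxymethyl)-5-(3-hydroxypropyl)-7-methoxybenzofuran-2-yl]-3-methoxybenzene-1,2-diol | COC(OC)c1c(-c2cc(OC)c(O)c(O)c2)oc2c(OC)cc(CCCO)cc12
A1 | alternative 1 | methyl (E)-3-(3-benzyloxy-4-hydroxy-5-methoxyphenyl)acrylate | COC(=O)/C=C/c1cc(OC)c(O)c(OCc2ccccc2)c1
A2 | alternative 1 | dihydroconiferyl alcohol [4-(3-hydroxypropyl)-2-methoxyphenol] | COc1cc(CCCO)ccc1O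
A3 | alternative 1 | methyl trans-2-(3-benzyloxy-4-hydroxy-5-methoxyphenyl)-5-(3-hydroxypropyl)-7-methoxy-2,3-dihydrobenzofuran-3-carboxylate (racemic, one enantiomer drawn) | COC(=O)[C@H]1[C@H](c2cc(OC)c(O)c(OCc3ccccc3)c2)Oc2c(OC)cc(CCCO)cc21
A4 | alternative 2 | 5-[3,4-bis(benzyloxy)-5-methoxyphenyl]furan-3-carbaldehyde | O=Cc1coc(-c2cc(OC)c(OCc3ccccc3)c(OCc3ccccc3)c2)c1
A5 | alternative 2 | dimethyl succinate | COC(=O)CCC(=O)OC
A6 | alternative 2 | (E)-4-{5-[3,4-bis(benzyloxy)-5-methoxyphenyl]furan-3-yl}-3-(methoxycarbonyl)but-3-enoic acid | COC(=O)/C(CC(=O)O)=C/c1coc(-c2cc(OC)c(OCc3ccccc3)c(OCc3ccccc3)c2)c1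
A7 | alternative 2 | methyl 7-acetoxy-2-[3,4-bis(benzyloxy)-5-methoxyphenyl]benzofuran-5-carboxylate | COC(=O)c1cc(OC(C)=O)c2oc(-c3cc(OC)c(OCc4ccccc4)c(OCc4ccccc4)c3)cc2c1
A8 | alternative 3 | methyl 3-{3-[3,4-bis(benzyloxy)-5-methoxybenzoyl]-7-methoxy-2-oxo-2,3-dihydrobenzofuran-5-yl}propanoate (C3 stereolabile) | COC(=O)CCc1cc(OC)c2OC(=O)C(C(=O)c3cc(OC)c(OCc4ccccc4)c(OCc4ccccc4)c3)c2c1
A9 | alternative 3 | methyl 2-[3,4-bis(benzyloxy)-5-methoxyphenyl]-7-methoxy-5-(3-methoxy-3-oxopropyl)benzofuran-3-carboxylate | COC(=O)CCc1cc(OC)c2oc(-c3cc(OC)c(OCc4ccccc4)c(OCc4ccccc4)c3)c(C(=O)OC)c2c1
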